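## Retrosynthetic overview

1. Target ⇒ final intermolecular Diels–Alder (norbornene and spiro centre formed last) between a 2‑acetoxy‑guaia‑1(5),3‑diene and the C11=C13 methylene lactone of O‑TBS 1‑hydroxyalantolactone.
2. Diene ⇐ in‑situ dehydration of a C4 tertiary carbinol ⇐ trans‑8,12‑lactone from an isopropenyl group (SeO2, then MnO2) ⇐ seven‑membered ring by carbonyl‑ene closure ⇐ Stork–Danheiser cyclopentenone ⇐ organocatalytic Michael addition of cyclopentane‑1,3‑dione to crotonaldehyde (sets C10).
3. Dienophile ⇐ cis‑lactone by intramolecular Tsuji–Trost alkylation then HWE methylenation ⇐ α′‑hydroxylation/Mitsunobu inversion ⇐ γ‑methylenation/hydrogenation (C4 methyl) ⇐ (S)‑Wieland–Miescher ketone.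
4. Ring order: decalin (purchased) → eudesmanolide lactone; cyclopentenone → cycloheptane → guaianolide lactone → cyclopentadiene → norbornene.

Assumption: the SMILES is followed literally; its eudesmanolide half is (1S,4R,7S,8S,10S), the antipode of natural 1β‑hydroxyalantolactone, so both halves are built de novo in that series.

This route is a paper proposal; no step has been run. Eudesmane and guaiane numbering is used in the names.

## Route

### Dienophile branch (steps 1–10)

Step 1
Reactants: 1, (S)‑Wieland–Miescher ketone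
Product: 2, (4aS,5S)‑5‑hydroxy‑4a‑methyl‑4,4a,5,6,7,8‑hexahydronaphthalen‑2(3H)‑one (OH cis to the angular methyl)
Conditions: NaBH4 (0.3 equiv), EtOH, −10 °C
Reagents that add atoms: none
Why: Chemoselective borohydride reduction of the saturated ketone; hydride adds anti to the axial angular methyl, giving the equatorial alcohol cis to CH3 (C1 = S).

Step 2
Reactants: 2
Product: 3, TBS ether of 2
Conditions: TBSOTf, 2,6‑lutidine, CH2Cl2, 0 °C
Reagents that add atoms: TBSOTf, CC(C)(C)[Si](C)(C)OS(=O)(=O)C(F)(F)F
Why: Silylation protects the hindered secondary alcohol for the enolate, Pd and dehydrating steps that follow.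

Step 3
Reactants: 3
Product: 4, 1‑OTBS‑11,12,13‑trinor‑eudesma‑4(15),5‑dien‑7‑one (4‑methylene dienone)
Conditions: CH2(OEt)2, POCl3, NaOAc, CHCl3, reflux
Reagents that add atoms: formaldehyde diethyl acetal, CCOCOCC
Why: γ‑Methylenation via the in‑situ dienol ether, which is alkoxymethylated at the γ‑carbon (C4) and loses EtOH (the 6‑methylene‑steroid reaction).

Step 4
Reactants: 4
Product: 5, 4‑methyl enone (C4 methyl cis to C10 methyl, 4R)
Conditions: H2 (1 atm), RhCl(PPh3)3, benzene/EtOH, rt
Reagents that add atoms: none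
Why: Wilkinson hydrogenation reduces only the exocyclic 1,1‑disubstituted alkene; H2 is delivered anti to the angular methyl, so the new methyl is cis to C10–CH3.

Step 5
Reactants: 5
Product: 6, 8‑hydroxy enone (8‑OH trans to C10–CH3, 8R)
Conditions: LDA, THF, −78 °C; then Davis oxaziridine
Reagents that add atoms: 2‑(phenylsulfonyl)‑3‑phenyloxaziridine, O=S(=O)(c1ccccc1)N1OC1c1ccccc1
Why: Kinetic α′‑enolate hydroxylation; the oxidant approaches anti to the 1,3‑related axial C10 methyl, and kinetic deprotonation leaves the γ‑C4 centre untouched.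

Step 6
Reactants: 6
Product: 7, 8‑O‑(diethylphosphonoacetyl) enone with inverted C8 (O cis to C10–CH3, 8S)
Conditions: (EtO)2P(O)CH2CO2H, PPh3, DIAD, THF, 0 °C → rt
Reagents that add atoms: diethylphosphonoacetic acid, CCOP(=O)(OCC)CC(=O)O
Why: Mitsunobu esterification proceeds with SN2 inversion, placing the C8 oxygen on the methyl face needed for the cis‑lactone and installing the future C11/C12 unit.

Step 7
Reactants: 7
Product: 8, 7‑hydroxy‑8‑acyloxy compound (7‑OH cis to 8‑O; 7R,8S)
Conditions: NaBH4, CeCl3·7H2O, MeOH, −78 °C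
Reagents that add atoms: none
Why: Luche 1,2‑reduction; hydride adds anti to the adjacent acyloxy group and the angular methyl, giving the cis‑7,8‑dioxygenated allylic alcohol.

Step 8
Reactants: 8
Product: 9, allylic methyl carbonate of 8
Conditions: ClCO2Me, pyridine, DMAP (cat.), CH2Cl2, 0 °C
Reagents that add atoms: methyl chloroformate, COC(=O)Cl
Why: Acylation converts the allylic alcohol into a Pd‑ionisable leaving group that releases methoxide as internal base.

Step 9
Reactants: 9
Product: 10, cis‑fused α‑(diethylphosphono)‑γ‑lactone (C7–C11 bond formed; 7R,8S; C11 epimers)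
Conditions: Pd2(dba)3·CHCl3 (5 mol %), dppe, THF, 60 °C
Reagents that add atoms: none
Why: Intramolecular Tsuji–Trost allylic alkylation; Pd ionises C7 with inversion and the tethered phosphonoacetate anion attacks C7 anti to Pd (net retention), closing the cis‑lactone with H7 on the face opposite C10–CH3 and avoiding the neopentyl C5 terminus.

Step 10
Reactants: 10
Product: 11, (1S,4R,7S,8S,10S)‑1‑(TBSO)‑eudesma‑5,11(13)‑dien‑12,8‑olide (O‑TBS ent‑1β‑hydroxyalantolactone)
Conditions: aq. HCHO, K2CO3, THF, rt
Reagents that add atoms: formaldehyde, C=O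
Why: Horner–Wadsworth–Emmons olefination of the α‑phosphono lactone with formaldehyde gives the α‑methylene lactone without touching any stereocentre.

### Diene branch (steps 11–21)

Step 11
Reactants: 12, cyclopentane‑1,3‑dione; 13, (E)‑crotonaldehyde
Product: 14, (4R)‑2‑hydroxy‑4‑methyl‑3,4,6,7‑tetrahydrocyclopenta[b]pyran‑5(2H)‑one (hemiacetal form of the Michael adduct)
Conditions: (S)‑α,α‑diphenylprolinol TMS ether (10 mol %), PhCO2H (10 mol %), CH2Cl2, 0 °C → rt
Reagents that add atoms: none
Why: Iminium‑catalysed (Jørgensen–Hayashi) asymmetric Michael addition; the dione attacks the enal β‑carbon on the face opposite the CPh2OTMS group, setting C10 (R), and the adduct closes to the hemiacetal.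

Step 12
Reactants: 14
Product: 15, 2‑methoxy acetal of 14 (anomer mixture)
Conditions: MeOH, PPTS, rt
Reagents that add atoms: methanol, CO
Why: Acid‑catalysed acetalisation masks the aldehyde and fixes the enol as a cyclic vinylogous ester for Stork–Danheiser chemistry.

Step 13
Reactants: 15
Product: 16, 6‑methyl derivative (guaiane C4 methyl; epimer mixture)
Conditions: LDA, THF, −78 °C; then MeI
Reagents that add atoms: iodomethane, CI
Why: Stork–Danheiser kinetic α′‑enolate alkylation; this stereocentre is destroyed later, and C10 is not acidic.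

Step 14
Reactants: 16
Product: 17, 6‑hydroxy‑6‑methyl derivative (tertiary carbinol; epimer mixture)
Conditions: KHMDS, THF, −78 °C; then Davis oxaziridine
Reagents that add atoms: 2‑(phenylsulfonyl)‑3‑phenyloxaziridine, O=S(=O)(c1ccccc1)N1OC1c1ccccc1
Why: Enolate α‑hydroxylation creates the throw‑away tertiary carbinol that is later eliminated to the C3=C4 alkene.

Step 15
Reactants: 17
Product: 18, (R)‑3‑(2‑allyl‑3‑hydroxy‑3‑methyl‑5‑oxocyclopent‑1‑en‑1‑yl)butanal
Conditions: allylMgBr (3 equiv), THF, −78 → 0 °C; then 1 M HCl, THF, rt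
Reagents that add atoms: allylmagnesium bromide, C=CC[Mg]Br; water, O
Why: Stork–Danheiser 1,2‑addition and hydrolytic enone transposition gives the tetrasubstituted enone (future C1=C5, C2=O) and unmasks the aldehyde; the β‑hydroxy ketone cannot dehydrate because that would give a cyclopentadienone.

Step 16
Reactants: 18
Product: 19, prenyl analogue of 18
Conditions: Grubbs II (5 mol %), 2‑methyl‑2‑butene/CH2Cl2, 40 °C
Reagents that add atoms: 2‑methyl‑2‑butene, CC=C(C)C
Why: Olefin cross‑metathesis converts the terminal allyl group into the trisubstituted prenyl ene donor; the tetrasubstituted enone is inert.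

Step 17
Reactants: 19
Product: 20, (7S,8R,10R)‑4,8‑dihydroxy‑guaia‑1(5),11(13)‑dien‑2‑one (8‑OH trans to 7‑isopropenyl and trans to C10–CH3; C4 epimers)
Conditions: Me2AlCl (3 equiv), CH2Cl2, −78 → −20 °C
Reagents that add atoms: none
Why: Lewis‑acid type‑I intramolecular carbonyl‑ene closure of the seven‑membered ring through a chair‑like transition state, with the new OH and isopropenyl pseudo‑equatorial (trans) and the C10 methyl pseudo‑axial (A1,2 strain with the C2 carbonyl), which sets C7 and C8.

Step 18
Reactants: 20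
Product: 21, 4,8,12‑trihydroxy‑guaia‑1(5),11(13)‑dien‑2‑one
Conditions: SeO2 (0.5 equiv), t‑BuOOH, CH2Cl2, rt
Reagents that add atoms: tert‑butyl hydroperoxide, CC(C)(C)OO; selenium dioxide, O=[Se]=O
Why: Selenium dioxide allylic oxidation (ene/[2,3]) of the electron‑rich isopropenyl methyl (CH3 preferred over the methine); the enone alkene is not attacked.

Step 19
Reactants: 21
Product: 22, (7S,8R,10R)‑4‑hydroxy‑2‑oxo‑guaia‑1(5),11(13)‑dien‑12,8‑olide (trans‑fused α‑methylene lactone)
Conditions: MnO2, CH2Cl2, rt
Reagents that add atoms: none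
Why: Oxidative lactonisation: the allylic alcohol is oxidised to the enal, which forms a lactol with C8–OH and is oxidised again, so the trans C7/C8 relationship is carried into the lactone.

Step 20
Reactants: 22
Product: 23, (2S)‑2,4‑dihydroxy‑guaia‑1(5),11(13)‑dien‑12,8‑olide (2‑OH on the face of C10–CH3)
Conditions: (R)‑Me‑CBS (20 mol %), catecholborane, toluene, −78 °C
Reagents that add atoms: none
Why: CBS reduction, matched with the substrate bias (hydride anti to the pseudo‑axial C10 methyl), sets C2 (S) for both C4 epimers; the lactone is untouched at −78 °C.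

Step 21
Reactants: 23
Product: 24, (2S,7S,8R,10R)‑2‑acetoxy‑4‑hydroxy‑guaia‑1(5),11(13)‑dien‑12,8‑olide
Conditions: Ac2O, pyridine, DMAP (cat.), CH2Cl2, 0 °C
Reagents that add atoms: acetic anhydride, CC(=O)OC(C)=O
Why: Selective acylation of the secondary allylic alcohol; the tertiary C4 carbinol does not react.

### Union (steps 22–23)

Step 22
Reactants: 24; 11 (3 equiv)
Product: 26, 1′‑O‑TBS derivative of the target, formed via the transient diene 25, (2S,7S,8R,10R)‑2‑acetoxy‑guaia‑1(5),3,11(13)‑trien‑12,8‑olide
Conditions: Martin sulfurane (1.5 equiv), CH2Cl2, −20 °C → rt, in the presence of 11; then concentrate to about 1 M in toluene, rt, 3 d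
Reagents that add atoms: none
Why: Dehydration of the tertiary allylic carbinol toward C3 gives the cyclopentadiene, which undergoes an endo intermolecular Diels–Alder reaction. C13H2 bonds to the substituted terminus C1 and the quaternary C11 to C3–H (steric regiocontrol). The diene is attacked anti to both C2–OAc and the pseudo‑axial C10–CH3, and the lactone on its convex face (syn to H7), which sets C1, C3 and the spiro C11′.

Step 23
Reactants: 26
Product: 27, target
Conditions: HF·pyridine, THF/pyridine, 0 °C → rt
Reagents that add atoms: none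
Why: Acidic fluoride desilylation frees the C1′ hydroxyl without affecting the acetate, the two lactones or the exocyclic methylene.

## Compound list

1 | (S)‑Wieland–Miescher ketone | O=C1CC[C@@]2(C)C(=C1)CCCC2=O | starting material
2 | (4aS,5S)‑hydroxy enone | O=C1CC[C@@]2(C)C(=C1)CCC[C@@H]2O | intermediate
3 | TBS ether of 2 | O=C1CC[C@@]2(C)C(=C1)CCC[C@@H]2O[Si](C)(C)C(C)(C)C | intermediate
4 | 4‑methylene dienone | O=C1CC[C@@]2(C)C(=C1)C(=C)CC[C@@H]2O[Si](C)(C)C(C)(C)C | intermediate
5 | 4‑methyl enone (4‑Me cis to 10‑Me) | O=C1CC[C@@]2(C)C(=C1)[C@H](C)CC[C@@H]2O[Si](C)(C)C(C)(C)C | intermediate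
6 | 8‑hydroxy enone (OH trans to 10‑Me) | O=C1[C@H](O)C[C@@]2(C)C(=C1)[C@H](C)CC[C@@H]2O[Si](C)(C)C(C)(C)C | intermediate
7 | 8‑O‑phosphonoacetate, C8 inverted | O=C1[C@@H](OC(=O)CP(=O)(OCC)OCC)C[C@@]2(C)C(=C1)[C@H](C)CC[C@@H]2O[Si](C)(C)C(C)(C)C | intermediate
8 | cis‑7‑hydroxy‑8‑acyloxy allylic alcohol | O[C@H]1[C@@H](OC(=O)CP(=O)(OCC)OCC)C[C@@]2(C)C(=C1)[C@H](C)CC[C@@H]2O[Si](C)(C)C(C)(C)C | intermediate
9 | allylic methyl carbonate | COC(=O)O[C@H]1[C@@H](OC(=O)CP(=O)(OCC)OCC)C[C@@]2(C)C(=C1)[C@H](C)CC[C@@H]2O[Si](C)(C)C(C)(C)C | intermediate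
10 | cis‑fused α‑phosphono lactone | CCOP(=O)(OCC)C1C(=O)O[C@H]2C[C@@]3(C)C(=C[C@@H]12)[C@H](C)CC[C@@H]3O[Si](C)(C)C(C)(C)C | intermediate
11 | O‑TBS ent‑1β‑hydroxyalantolactone (dienophile) | C=C1C(=O)O[C@H]2C[C@@]3(C)C(=C[C@@H]12)[C@H](C)CC[C@@H]3O[Si](C)(C)C(C)(C)C | intermediate
12 | cyclopentane‑1,3‑dione | O=C1CCC(=O)C1 | starting material
13 | (E)‑crotonaldehyde | C/C=C/C=O | starting material
14 | (4R)‑Michael adduct, hemiacetal | O=C1CCC2=C1[C@H](C)CC(O)O2 | intermediate
15 | methyl acetal (vinylogous ester) | O=C1CCC2=C1[C@H](C)CC(OC)O2 | intermediate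
16 | α′‑methyl vinylogous ester | O=C1C(C)CC2=C1[C@H](C)CC(OC)O2 | intermediate
17 | α′‑hydroxy‑α′‑methyl vinylogous ester | O=C1C(C)(O)CC2=C1[C@H](C)CC(OC)O2 | intermediate
18 | allyl enone aldehyde | C=CCC1=C([C@H](C)CC=O)C(=O)CC1(C)O | intermediate
19 | prenyl enone aldehyde | CC(C)=CCC1=C([C@H](C)CC=O)C(=O)CC1(C)O | intermediate
20 | ene product (hydroazulenone) | C=C(C)[C@@H]1CC2=C(C(=O)CC2(C)O)[C@H](C)C[C@H]1O | intermediate
21 | C12 allylic alcohol | C=C(CO)[C@@H]1CC2=C(C(=O)CC2(C)O)[C@H](C)C[C@H]1O | intermediate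
22 | 4‑hydroxy‑2‑oxo guaianolide | C=C1C(=O)O[C@@H]2C[C@@H](C)C3=C(C[C@@H]12)C(C)(O)CC3=O | intermediate
23 | (2S)‑2,4‑diol guaianolide | C=C1C(=O)O[C@@H]2C[C@@H](C)C3=C(C[C@@H]12)C(C)(O)C[C@@H]3O | intermediate
24 | 2‑acetoxy‑4‑hydroxy guaianolide | C=C1C(=O)O[C@@H]2C[C@@H](C)C3=C(C[C@@H]12)C(C)(O)C[C@@H]3OC(C)=O | intermediate
25 | 2‑acetoxy‑guaia‑1(5),3,11(13)‑trien‑12,8‑olide (transient diene) | C=C1C(=O)O[C@@H]2C[C@@H](C)C3=C(C[C@@H]12)C(C)=C[C@@H]3OC(C)=O | intermediate
26 | 1′‑O‑TBS derivative of the target | C=C1C(=O)O[C@@H]2C[C@@H](C)[C@]34C[C@]5(C(=O)O[C@H]6C[C@@]7(C)C(=C[C@H]65)[C@H](C)CC[C@@H]7O[Si](C)(C)C(C)(C)C)[C@H](C(C)=C3C[C@@H]12)[C@@H]4OC(C)=O | intermediate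
27 | target | C=C1C(=O)O[C@@H]2C[C@@H](C)[C@]34C[C@]5(C(=O)O[C@H]6C[C@@]7(C)C(=C[C@H]65)[C@H](C)CC[C@@H]7O)[C@H](C(C)=C3C[C@@H]12)[C@@H]4OC(C)=O | target

Compounds 16–24 are carried as C4‑epimer mixtures (15–17 also as anomers); both converge on the single diene 25.

## Summary

Total steps: 23 (10 for the dienophile, 11 for the diene precursor, 2 after union).
Longest linear sequence: 13 steps (steps 11–23, from cyclopentane‑1,3‑dione).

Three steps most likely to fail, each with a fallback that changes the approach:

1. **Step 22 (diene generation and Diels–Alder).** The 5‑acetoxycyclopentadiene can undergo [1,5]‑H shift or react with its own methylene lactone, and simple 5‑acetoxycyclopentadienes prefer attack syn to OAc, whereas the target needs anti.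
   Fallback: oxidise 23 at C2 and use the corresponding cyclopentadienone ketal (no migrating hydrogen) as the diene. After cycloaddition, hydrolyse to the norbornen‑7‑one, set the bridge carbinol by an equilibrating reduction (kinetic hydride should favour the wrong epimer), then acetylate.

2. **Step 17 (seven‑membered carbonyl‑ene).** Ring size and C7/C8 control relative to C10 are uncertain.
   Fallback: cross‑metathesise 18 with methyl 2‑(bromomethyl)acrylate and close the ring by intramolecular Nozaki–Hiyama–Kishi allylation (CrCl2). This forms the C7–C8 bond and the α‑methylene lactone together and replaces steps 16–19.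

3. **Step 9 (ester‑tethered intramolecular Tsuji–Trost).** The s‑trans ester conformation or β‑hydride elimination may prevent closure.
   Fallback: drop the tether. Alkylate the C7 allylic carbonate intermolecularly with dimethyl malonate (net retention) on the 8‑epi C8 mesylate. Then close the lactone by carboxylate SN2 displacement at C8 (inversion) and install the methylene by decarboxylative Mannich reaction.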